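Assumption: the alkyl group of the target is read as the unbranched C21 chain (henicosan-1-yl), which makes the target henicosyl 2,3-dihydroxybenzoate, C28H48O4, with no stereocentre; henicosan-1-ol and tris(trimethylsilyloxy)ethylene are taken as catalogue compounds.

## The problem

Target 13 is the ester of henicosan-1-ol with 2,3-dihydroxybenzoic acid: one benzene ring, one unbranched C21 chain and no stereocentre, so the difficulty lies in chemoselectivity and in the substitution pattern, not in control in space. The ring carries CO2R on C1 and OH on C2 and C3, three contiguous carbons, while C4, C5 and C6 are unsubstituted CH groups. The ester bond joins a waxy, sparingly soluble primary alcohol, which cannot serve as solvent or be used in large excess, to an acid whose own phenols compete as nucleophiles once the carboxyl group is activated. The free catechol is the fragile part: it is oxidized to the ortho-quinone by air in base or by most oxidants, it chelates metals, and the neighbouring ester rules out hydroxide, alkoxide or harsh Lewis-acid deprotection, so the catechol should appear last under neutral or weakly acidic, non-oxidizing conditions. The feature that makes the key step possible is that ring atoms C1, C6, C5 and C4 (ester on C1, hydrogen on the others) are exactly C3 to C6 of a 3-alkoxycarbonyl-2-pyrone, in which the future ester is the activating group of an electron-poor diene, while C2–C3 with their two oxygens form a two-carbon unit at the oxidation level of glycolic acid, available as an electron-rich 1,1,2-trioxygenated alkene. Because both carbons of that unit keep an oxygen, either orientation of a [4+2] union gives the same 1,2,3-pattern, and the O–C(=O) bridge of the pyrone can leave as CO2, so the benzene ring can be made with the ester and both hydroxyls in place in one operation. The C21 alcohol is the costly component and should enter in a step that uses it close to 1:1.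

## Retrosynthesis

13 back to 12. The two phenolic O–H bonds are replaced by O–SiMe3. This adds no complexity and is not a separate protection: the silyl groups arrive with the reagent of the ring-forming step. It places the appearance of the catechol in the final operation. The forward reaction only has to cleave two aryl silyl ethers without transesterifying the henicosyl ester.

12 back to 8 and 9, through 11 and 10. Two ring bonds of the arene are cut, C1–C2 and C3–C4 (arene numbering), after formally returning a silyloxy group and a hydrogen to C2/C3 (11) and re-inserting the O–C(=O) bridge between C1 and C4 (10). This leaves the pyrone ester 8 as the four-carbon diene and the ketene acetal 9 as the two-carbon partner. Against the neighbouring cuts, this one puts the ester on the diene, where it is the activating group, and puts both oxygens on one commercial reagent. It also makes the orientation of the cycloaddition irrelevant, because both carbons of 9 keep an oxygen. The precursor 8 has no arene, no phenol and no stereocentre. The forward reaction must achieve an inverse-electron-demand cycloaddition with a trisubstituted silyl ketene acetal, cycloreversion of the bridge, and loss of one silyloxy group with the adjacent hydrogen.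

8 back to 5 and 6, through 7. The acyl C–O bond of the ester is cut. At the pyrone stage the acid 5 has no hydroxyl group, so after activation as the chloride 7 the alcohol 6 is the only nucleophile present and can be used in near-equimolar amount. Building the pyrone on a henicosyl malonate instead would carry the expensive chain through more steps and raise the question of which ester closes the lactone. The forward reaction must acylate without a nucleophilic catalyst that could add to C6 of the pyrone.

5 back to 3, through 4. The lactone bond O1–C2 of the pyrone is cut and the carboxyl group is returned to the cyclic acylal of a dioxanedione. The enol oxygen of 4 is placed to attack one ring carbonyl of a very good acylating group, and the ring-opening that follows sets the carboxylic acid free without a separate ester hydrolysis. Hydrolysing a pyrone ester in the presence of the base-sensitive pyrone ring is thereby avoided. The forward reaction needs hydrolysis of one enol ether, E to Z equilibration of the enol, and lactonization faster than hydrolytic loss of the dioxanedione ring.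

3 back to 1 and 2. The C=C bond between the dioxanedione carbon and the three-carbon chain is cut, which gives the C–H acid 1 and the bis-acetal 2, both commodity chemicals. The forward reaction is a Knoevenagel-type condensation with loss of three molecules of alcohol.

## Roads not taken

Alternative 1: The most obvious cut is the acyl C–O bond of 13 itself, giving 2,3-dihydroxybenzoic acid A1 and 6. The forward key step is a Fischer esterification, or a Mitsunobu esterification of unprotected A1. The protected variant converts A1 into 2,3-bis(benzyloxy)benzoic acid A2, couples it with 6 by a carbodiimide to henicosyl 2,3-bis(benzyloxy)benzoate A3, and ends with hydrogenolysis. In step count the unprotected variant is shorter than the chosen route, and that is conceded. It is set aside for three reasons: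
- It buys the complete 1,2,3-pattern and contributes nothing to its construction.
- The Fischer reaction is an equilibrium in which neither partner can be the solvent, and the carbonyl group is deactivated by the hydrogen bond from the C2 hydroxyl.
- Any activation of A1 (carbodiimide, acid chloride, or the phosphonium chemistry of the Mitsunobu reaction) exposes two phenols to acylation or alkylation. The by-products carry the same C21 chain and have nearly the polarity of the product.

The protected variant removes the third problem but needs about four steps of pure protecting-group traffic. The chosen plan uses the same number of steps, never has a phenol present while an electrophile is in the flask, and forms the catechol and the ring together.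

Alternative 2: Both bonds at the carbonyl carbon are cut, aryl C1–C(=O) and C(=O)–O, which gives an aryl bromide, carbon monoxide and 6. The forward key step is a three-component alkoxycarbonylation of 4-bromo-2,2-dimethyl-1,3-benzodioxole A4 (Pd(OAc)2, Xantphos, CO, Et3N, toluene, 90 °C; oxidative addition to zerovalent palladium, CO insertion, alcoholysis of the acylpalladium species by 6). This gives henicosyl 2,2-dimethyl-1,3-benzodioxole-4-carboxylate A5, followed by acid cleavage of the ketal. The chosen plan is preferred for these reasons:
- A4 is not a commodity, and its 1,2,3-pattern has to be set beforehand by directed lithiation and bromination, so the pattern is again bought with steps.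
- The catechol must still be masked and unmasked, and unmasking needs strong aqueous acid next to the ester.
- The acylpalladium intermediate must be captured by an alcohol used at about one equivalent, which favours reduction and decarbonylation pathways.
- Palladium must then be removed from a chelating catechol.

The step count would be no lower than four.

Alternative 3: The ring is kept but its oxidation level is cut, by carrying a saturated ring and aromatizing late. Ethyl 2-oxocyclohexane-1-carboxylate A6 is transesterified thermally with 6 to henicosyl 2-oxocyclohexane-1-carboxylate A7 (neutral, 1:1, a very good way to attach the chain). A7 is oxidized at C3 to henicosyl 2,3-dioxocyclohexane-1-carboxylate A8, and the forward key step is the dehydrogenation of A8 to 13 (loss of four hydrogens; I2/DMSO or palladium on carbon). The weak points are structural: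
- Oxidants attack A7 through its more stable enol, which is the one conjugated with the ester, so C1 and not C3 is functionalized, and a substituent on C1 blocks aromatization.
- The final dehydrogenation is an oxidation run in the presence of its own product, a catechol that is more easily oxidized than the substrate.

The chosen plan is redox-neutral throughout, because 9 brings in the oxidation level of the catechol.

Key step: step 4

## Route

Step 1
Reactants: 1 2,2-dimethyl-1,3-dioxane-4,6-dione (Meldrum's acid); 2 1,1,3,3-tetramethoxypropane
Product: 3 5-[(2E)-3-methoxyprop-2-en-1-ylidene]-2,2-dimethyl-1,3-dioxane-4,6-dione
Conditions: neat 2 (1.5 equiv), 75 °C, MeOH distilled off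
Reagents that add atoms: none
Why: Knoevenagel-type condensation of the cyclic C–H acid 1 with the vinylogous oxocarbenium ion that 2 forms by acid-promoted loss of methanol (1 is acidic enough to start this); two further eliminations of methanol leave the push–pull diene 3. The same reaction type of 1 with orthoesters and with this bis-acetal is established.

Step 2
Reactants: 3 5-[(2E)-3-methoxyprop-2-en-1-ylidene]-2,2-dimethyl-1,3-dioxane-4,6-dione
Product: 5 2-oxo-2H-pyran-3-carboxylic acid, via hydroxyallylidene enol 4 (not isolated)
Conditions: HCO2H–H2O (9:1), 60 °C
Reagents that add atoms: water, O
Why: Addition–elimination of water at the methoxy-bearing terminus gives enol 4, whose Z form (reached through the aldehyde tautomer) attacks one of the strongly acylating ring carbonyls in a 6-exo-trig lactonization; collapse of the acylal releases acetone and the free carboxylic acid. This is the aliphatic counterpart of the synthesis of coumarin-3-carboxylic acids from salicylaldehydes and 1, and aqueous formic acid is the classical medium for closing 3-alkoxyallylidene malonates to 2-pyrones.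

Step 3
Reactants: 5 2-oxo-2H-pyran-3-carboxylic acid; 6 henicosan-1-ol
Product: 8 henicosyl 2-oxo-2H-pyran-3-carboxylate, via 2-oxo-2H-pyran-3-carbonyl chloride 7 (not isolated)
Conditions: (COCl)2, cat. DMF, CH2Cl2, 0 to 23 °C, then evaporate; 6 (1.0 equiv), toluene, 60 °C, N2 stream
Reagents that add atoms: none
Why: Acid chloride formation through the chloroiminium salt from DMF and oxalyl chloride, then acylation of the primary alcohol without base or nucleophilic catalyst, so that nothing in the flask can add to C6 of the electrophilic pyrone. Acid 5 has no hydroxyl group, so 6 is the only nucleophile and reacts in near-equimolar amount while HCl is swept out.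

Step 4
Reactants: 8 henicosyl 2-oxo-2H-pyran-3-carboxylate; 9 tris(trimethylsilyloxy)ethylene
Product: 13 henicosyl 2,3-dihydroxybenzoate, via bridged lactone cycloadduct 10 (not isolated), via tris(trimethylsilyloxy)cyclohexadiene ester 11 (not isolated), via bis(trimethylsilyl) ether 12 (not isolated)
Conditions: 9 (2.5 equiv), toluene, 110 °C, sealed, Ar; then MeOH, cat. citric acid, 23 °C
Reagents that add atoms: none
Why: Inverse-electron-demand Diels–Alder reaction: the diene C3–C6 of the pyrone, whose LUMO is lowered by the C3 ester and the lactone carbonyl, combines with the HOMO of the trioxygenated ketene acetal 9 in a concerted but asynchronous [4+2] closure that forms the six-membered carbocycle as the bridged lactone 10, the nucleophilic CH(OSiMe3) carbon being expected to bond to C6 and the acetal carbon to C3. Retro-[4+2] loss of CO2 from 10 gives diene 11, 1,2-elimination of Me3SiOH across the ketal carbon and the adjacent CH(OSiMe3) gives the aromatic bis(silyl ether) 12, and methanolysis of the two aryl O–Si bonds releases 13. The closest known reaction type is the conversion of 3-alkoxycarbonyl-2-pyrones into salicylates with 1,1-dialkoxyethylenes (cycloaddition, loss of CO2, loss of alcohol). The stereocentres of 10 and 11 are transient and all erased on aromatization, so neither endo/exo nor facial selectivity is needed. Regioselectivity is not needed either, because both carbons of 9 carry an oxygen that survives and either orientation ends in the same 1,2,3-pattern. What the step does need is ring closure in preference to silyl transfer within a zwitterionic Michael-type adduct; a non-polar solvent and the absence of any Lewis acid favour the concerted path. If part of 11 survives the heating, the acidic methanol converts it by ketal cleavage and enolization into the same catechol, and the henicosyl ester is not exchanged at 23 °C with a weak acid.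

## Compound list

1 | 2,2-dimethyl-1,3-dioxane-4,6-dione (Meldrum's acid) | CC1(C)OC(=O)CC(=O)O1 | starting material
2 | 1,1,3,3-tetramethoxypropane | COC(CC(OC)OC)OC | starting material
3 | 5-[(2E)-3-methoxyprop-2-en-1-ylidene]-2,2-dimethyl-1,3-dioxane-4,6-dione | CO/C=C/C=C1C(=O)OC(C)(C)OC1=O | intermediate
4 | 5-[(2Z)-3-hydroxyprop-2-en-1-ylidene]-2,2-dimethyl-1,3-dioxane-4,6-dione (not isolated) | O/C=C\C=C1C(=O)OC(C)(C)OC1=O | intermediate
5 | 2-oxo-2H-pyran-3-carboxylic acid | OC(=O)C1=CC=COC1=O | intermediate
6 | henicosan-1-ol | CCCCCCCCCCCCCCCCCCCCCO | starting material
7 | 2-oxo-2H-pyran-3-carbonyl chloride (not isolated) | ClC(=O)C1=CC=COC1=O | intermediate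
8 | henicosyl 2-oxo-2H-pyran-3-carboxylate | CCCCCCCCCCCCCCCCCCCCCOC(=O)C1=CC=COC1=O | intermediate
9 | tris(trimethylsilyloxy)ethylene | C[Si](C)(C)OC=C(O[Si](C)(C)C)O[Si](C)(C)C | starting material
10 | henicosyl 3-oxo-7,8,8-tris(trimethylsilyloxy)-2-oxabicyclo[2.2.2]oct-5-ene-4-carboxylate (racemic, mixture of C7 epimers, not isolated) | CCCCCCCCCCCCCCCCCCCCCOC(=O)C12C=CC(OC1=O)C(O[Si](C)(C)C)C2(O[Si](C)(C)C)O[Si](C)(C)C | intermediate
11 | henicosyl 5,6,6-tris(trimethylsilyloxy)cyclohexa-1,3-diene-1-carboxylate (racemic, not isolated) | CCCCCCCCCCCCCCCCCCCCCOC(=O)C1=CC=CC(O[Si](C)(C)C)C1(O[Si](C)(C)C)O[Si](C)(C)C | intermediate
12 | henicosyl 2,3-bis(trimethylsilyloxy)benzoate (not isolated) | CCCCCCCCCCCCCCCCCCCCCOC(=O)c1cccc(O[Si](C)(C)C)c1O[Si](C)(C)C | intermediate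
13 | henicosyl 2,3-dihydroxybenzoate | CCCCCCCCCCCCCCCCCCCCCOC(=O)c1cccc(O)c1O | target

## Step count and risks

Total step count: 4. Longest linear sequence: 4 steps (1 to 3 to 5 to 8 to 13); 2, 6 and 9 enter as purchased components.

Step 4 (key step). The most likely failure is that ring closure does not keep pace with other fates of the dienophile. The trisubstituted, hindered silyl ketene acetal may add only through its CH carbon to C6 and then transfer a silyl group to the pyrone oxygen, which is an open-chain Michael-type addition without cycloadduct. Alternatively it may be consumed by thermal desilylation before the electron-poor diene has reacted. Loss of CO2 and aromatization are not the concern, since both are driven by gas evolution and aromaticity. The fallback abandons ring construction and buys the arene. It sets out from 6, which is esterified chemoselectively with 2,3-dihydroxybenzoic acid A1 under Mitsunobu conditions (PPh3, diisopropyl azodicarboxylate, THF, 0 to 23 °C). The carboxylic acid, far more acidic than the phenols, is the pronucleophile that attacks the alkoxyphosphonium ion of 6. The fallback comes back to the route at 13 and makes no new compound (F0).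

Step 2. The most likely failure is hydrolytic opening of the dioxanedione ring and decarboxylation of the resulting malonic acid, or retro-Knoevenagel cleavage, before the enol has reached the Z geometry and lactonized. The fallback installs the chain first and lets a tert-butyl ester act as the leaving group of the lactonization. It sets out from 6 and 2. Alcohol 6 is coupled with tert-butyl hydrogen malonate F1 (EDC·HCl, cat. DMAP, CH2Cl2) to tert-butyl henicosyl malonate F2. F2 is condensed with 2 (Ac2O, cat. ZnCl2, 90 °C) to 1-tert-butyl 3-henicosyl 2-[(2E)-3-methoxyprop-2-en-1-ylidene]propanedioate F3. Treatment with CF3CO2H (CH2Cl2, 23 °C) closes the lactone through the tert-butyl ester carbonyl with loss of isobutene and methanol, and only the primary henicosyl ester is retained. The fallback comes back to the route at 8 and bypasses steps 2 and 3.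

Step 3. The most likely failure is addition of chloride or of the alcohol to C6 of the pyrone once the carbonyl group is activated as the chloride, which leads to ring-opening, together with incomplete acylation because 6 dissolves poorly. The fallback reverses the polarity of the ester formation, so that the pyrone carbonyl is never activated. It sets out from 6, which is converted into 1-bromohenicosane F4 by an Appel reaction (CBr4, PPh3, CH2Cl2, 0 to 23 °C). The potassium carboxylate of 5 is then alkylated with F4 at oxygen (KHCO3, DMF, 50 °C), forming the O–CH2 bond instead of the acyl–O bond. The fallback comes back to the route at 8.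

## Further compounds

F0 | step 4 | none | none
F1 | step 2 | tert-butyl hydrogen malonate | CC(C)(C)OC(=O)CC(=O)O
F2 | step 2 | tert-butyl henicosyl malonate | CCCCCCCCCCCCCCCCCCCCCOC(=O)CC(=O)OC(C)(C)C
F3 | step 2 | 1-tert-butyl 3-henicosyl 2-[(2E)-3-methoxyprop-2-en-1-ylidene]propanedioate | CCCCCCCCCCCCCCCCCCCCCOC(=O)C(=C/C=C/OC)C(=O)OC(C)(C)C
F4 | step 3 | 1-bromohenicosane | CCCCCCCCCCCCCCCCCCCCCBr
A1 | alternative 1 | 2,3-dihydroxybenzoic acid | OC(=O)c1cccc(O)c1O
A2 | alternative 1 | 2,3-bis(benzyloxy)benzoic acid | OC(=O)c1cccc(OCc2ccccc2)c1OCc1ccccc1
A3 | alternative 1 | henicosyl 2,3-bis(benzyloxy)benzoate | CCCCCCCCCCCCCCCCCCCCCOC(=O)c1cccc(OCc2ccccc2)c1OCc1ccccc1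
A4 | alternative 2 | 4-bromo-2,2-dimethyl-1,3-benzodioxole | CC1(C)Oc2cccc(Br)c2O1
A5 | alternative 2 | henicosyl 2,2-dimethyl-1,3-benzodioxole-4-carboxylate | CCCCCCCCCCCCCCCCCCCCCOC(=O)c1cccc2OC(C)(C)Oc12
A6 | alternative 3 | ethyl 2-oxocyclohexane-1-carboxylate | CCOC(=O)C1CCCCC1=O
A7 | alternative 3 | henicosyl 2-oxocyclohexane-1-carboxylate | CCCCCCCCCCCCCCCCCCCCCOC(=O)C1CCCCC1=O
A8 | alternative 3 | henicosyl 2,3-dioxocyclohexane-1-carboxylate | CCCCCCCCCCCCCCCCCCCCCOC(=O)C1CCCC(=O)C1=O
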